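**Retrosynthetic overview**
1. The target (griseophenone A) is an achiral benzophenone. Neither ring is built: ring A is bought as 1-chloro-2,4-dimethoxybenzene (chlorine position purchased) and ring B as 2,4-dihydroxy-6-methylbenzaldehyde.
2. Last disconnection: the pivaloyl protecting group on the ring B 4-OH.
3. Key (new) disconnection: ring A C2–OH back to C2–H, by ketone-directed C–H hydroxylation of the 5-chloro-2,4-dimethoxyphenyl ketone, whose only ortho C–H lies between C=O and C–Cl.
4. Aryl–C(=O) bond: Friedel–Crafts acylation of the chlorodimethoxybenzene by the ring B benzoic acid (acylium route).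
5. Ring B acid: selective 4-O-pivaloylation, 2-O-methylation, Pinnick oxidation.

Assumption: the target has no stereocentre, so "single enantiomer" requires no stereocontrol; the SMILES is taken as written.

**Route**

Step 1
Reactants: 1 2,4-dihydroxy-6-methylbenzaldehyde
Product: 2 4-formyl-3-hydroxy-5-methylphenyl pivalate
Conditions: PivCl (1.05 equiv), Et3N (1.2 equiv), CH2Cl2, −20 to 0 °C
Reagents that add atoms: pivaloyl chloride, CC(C)(C)C(=O)Cl
Why: Chemoselective phenol O-acylation; the 4-OH is free and more acidic, while the 2-OH is hydrogen-bonded to and flanked by the formyl group, so one equivalent of the bulky acyl chloride esterifies only the 4-OH.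

Step 2
Reactants: 2 4-formyl-3-hydroxy-5-methylphenyl pivalate
Product: 3 4-formyl-3-methoxy-5-methylphenyl pivalate
Conditions: MeI (3 equiv), K2CO3 (1.5 equiv), dry DMF, 20 °C
Reagents that add atoms: iodomethane, CI
Why: Williamson O-methylation of the remaining chelated phenol; the hindered aryl pivalate tolerates K2CO3 in dry DMF at room temperature.

Step 3
Reactants: 3 4-formyl-3-methoxy-5-methylphenyl pivalate
Product: 4 2-methoxy-6-methyl-4-(pivaloyloxy)benzoic acid
Conditions: NaClO2 (3 equiv), NaH2PO4 (3 equiv), 2-methyl-2-butene (10 equiv), t-BuOH/H2O 3:1, 20 °C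
Reagents that add atoms: sodium chlorite NaClO2, [Na+].[O-]Cl=O
Why: Pinnick oxidation converts the hindered aryl aldehyde to the acid under buffered conditions that leave the ester and ethers alone, the alkene scavenging HOCl so the ring is not chlorinated.

Step 4
Reactants: 4 2-methoxy-6-methyl-4-(pivaloyloxy)benzoic acid; 5 1-chloro-2,4-dimethoxybenzene
Product: 7 4-(5-chloro-2,4-dimethoxybenzoyl)-3-methoxy-5-methylphenyl pivalate, via mixed trifluoroacetic anhydride 6 (not isolated)
Conditions: (CF3CO)2O (2.5 equiv), CH2Cl2, 20 °C, 30 min; then 5 (1.2 equiv), TfOH (10 mol%), 0 to 20 °C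
Reagents that add atoms: trifluoroacetic anhydride, O=C(OC(=O)C(F)(F)F)C(F)(F)F (its trifluoroacetyl group is carried only by intermediate 6)
Why: Friedel–Crafts acylation; the di-ortho-substituted aroyl trifluoroacetate ionises to a stabilised acylium ion that attacks 5 at C5 (para to one methoxy, ortho to the other), the site between the two methoxy groups being too crowded and C6 unactivated.

Step 5
Reactants: 7 4-(5-chloro-2,4-dimethoxybenzoyl)-3-methoxy-5-methylphenyl pivalate
Product: 9 4-(3-chloro-2-hydroxy-4,6-dimethoxybenzoyl)-3-methoxy-5-methylphenyl pivalate, via aryl trifluoroacetate 8 (not isolated)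
Conditions: Pd(OCOCF3)2 (10 mol%), K2S2O8 (2 equiv), CF3CO2H, 50 °C; then evaporation, THF/H2O, 20 °C
Reagents that add atoms: trifluoroacetic acid, OC(=O)C(F)(F)F (supplies the new oxygen atom; its trifluoroacetyl part stays only in intermediate 8)
Why: Proposed new method: ketone-directed ortho-C–H oxygenation at a C–H flanked by chlorine and the acyl group of a tri-ortho-substituted polyalkoxybenzophenone, which has not been shown; the carbonyl oxygen (coplanar with ring A because the di-ortho-substituted ring B is twisted out of conjugation) binds electrophilic divalent palladium trifluoroacetate, concerted metalation–deprotonation at the only ortho C–H in the molecule (acidified by the adjacent C–Cl) gives a five-membered palladacycle, K2S2O8 oxidises it to tetravalent palladium, and C–O reductive elimination gives the electron-poor aryl trifluoroacetate 8 (no over-oxidation, no phenolic coupling since the ring B oxygen is acylated), which hydrolyses on work-up; closest known reaction type: palladium-catalysed ketone-directed ortho-hydroxylation of simple aryl ketones with persulfate or hypervalent iodine oxidants in trifluoroacetic acid.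

Step 6
Reactants: 9 4-(3-chloro-2-hydroxy-4,6-dimethoxybenzoyl)-3-methoxy-5-methylphenyl pivalate
Product: 10 (3-chloro-2-hydroxy-4,6-dimethoxyphenyl)(4-hydroxy-2-methoxy-6-methylphenyl)methanone
Conditions: LiOH·H2O (3 equiv), THF/H2O 3:1, 0 to 20 °C; then 1 M HCl
Reagents that add atoms: none
Why: Saponification of the aryl pivalate (phenoxide leaving group) at room temperature leaves the methyl ethers, aryl chloride and hindered diaryl ketone untouched and is too mild for base-induced xanthone closure.

**Compound list**
1 | 2,4-dihydroxy-6-methylbenzaldehyde | Cc1cc(O)cc(O)c1C=O | starting material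
2 | 4-formyl-3-hydroxy-5-methylphenyl pivalate | Cc1cc(OC(=O)C(C)(C)C)cc(O)c1C=O | intermediate
3 | 4-formyl-3-methoxy-5-methylphenyl pivalate | Cc1cc(OC(=O)C(C)(C)C)cc(OC)c1C=O | intermediate
4 | 2-methoxy-6-methyl-4-(pivaloyloxy)benzoic acid | Cc1cc(OC(=O)C(C)(C)C)cc(OC)c1C(=O)O | intermediate
5 | 1-chloro-2,4-dimethoxybenzene | COc1ccc(Cl)c(OC)c1 | starting material
6 | 2-methoxy-6-methyl-4-(pivaloyloxy)benzoic trifluoroacetic anhydride (not isolated) | Cc1cc(OC(=O)C(C)(C)C)cc(OC)c1C(=O)OC(=O)C(F)(F)F | intermediate
7 | 4-(5-chloro-2,4-dimethoxybenzoyl)-3-methoxy-5-methylphenyl pivalate | COc1cc(OC)c(Cl)cc1C(=O)c1c(C)cc(OC(=O)C(C)(C)C)cc1OC | intermediate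
8 | 4-[3-chloro-4,6-dimethoxy-2-(trifluoroacetoxy)benzoyl]-3-methoxy-5-methylphenyl pivalate (not isolated) | COc1cc(OC)c(Cl)c(OC(=O)C(F)(F)F)c1C(=O)c1c(C)cc(OC(=O)C(C)(C)C)cc1OC | intermediate
9 | 4-(3-chloro-2-hydroxy-4,6-dimethoxybenzoyl)-3-methoxy-5-methylphenyl pivalate | COc1cc(OC)c(Cl)c(O)c1C(=O)c1c(C)cc(OC(=O)C(C)(C)C)cc1OC | intermediate
10 | (3-chloro-2-hydroxy-4,6-dimethoxyphenyl)(4-hydroxy-2-methoxy-6-methylphenyl)methanone | COc1cc(OC)c(C(=O)c2c(C)cc(O)cc2OC)c(O)c1Cl | target

**Count and risks**
Total step count: 6. Longest linear sequence: 6 steps (1 to 10; arene 5 is bought and enters at step 4).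

The three steps most likely to fail:

Most at risk is the new hydroxylation (step 5). Palladation next to chlorine may be slow, and warm CF3CO2H with persulfate could cause protodeacylation or oxidation of the electron-rich rings. The fallback uses known chemistry only, sets out from acid 4 and comes back to the route at 9; the phenol oxygen is bought instead of made. Acid 4 is converted with (CF3CO)2O in CH2Cl2 into mixed anhydride 6, which acylates commercially available 2-chloro-3,5-dimethoxyphenol F1 at the free position ortho to its hydroxyl group. This is the classical Friedel–Crafts C-acylation of a phloroglucinol-type phenol. Aqueous NaHCO3 work-up cleaves any phenyl trifluoroacetate, and chromatography removes the para-acylated isomer to give 9.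

Second is the acylation (step 4). Acid 4 may ionise poorly because of its electron-withdrawing pivaloyloxy group, or 5 may be trifluoroacetylated. The fallback reverses the polarity, sets out from aldehyde 3 and arene 5 and comes back at 7. Arene 5 is brominated para to its 2-methoxy group (NBS, MeCN, 20 °C) to 1-bromo-5-chloro-2,4-dimethoxybenzene F2. Bromine–magnesium exchange (iPrMgCl·LiCl, THF, −15 °C, C–Cl untouched) gives (5-chloro-2,4-dimethoxyphenyl)magnesium chloride F3, used in solution. It adds to the formyl group of 3 at −40 °C, faster than to the hindered pivalate, giving racemic 4-[(5-chloro-2,4-dimethoxyphenyl)(hydroxy)methyl]-3-methoxy-5-methylphenyl pivalate F4. Dess–Martin periodinane (CH2Cl2, 20 °C) erases that stereocentre and gives ketone 7.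

Third is the methylation (step 2). Under K2CO3 the phenoxide of 2 may take a pivaloyl group from another molecule and scramble the ester. The fallback changes the protecting-group order so the ester never meets the basic methylation; it sets out from 1 and comes back at 3. Aldehyde 1 is protected selectively at the 4-OH (MOMCl, iPr2NEt, CH2Cl2, 0 °C) to 2-hydroxy-4-(methoxymethoxy)-6-methylbenzaldehyde F5. Methylation (MeI, K2CO3, DMF) gives 2-methoxy-4-(methoxymethoxy)-6-methylbenzaldehyde F6. Acetal cleavage (3 M HCl, THF, 40 °C) gives 4-hydroxy-2-methoxy-6-methylbenzaldehyde F7, which is pivaloylated (PivCl, Et3N, CH2Cl2, 0 °C) to 3.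

**Further compounds**
F1 | step 5 | 2-chloro-3,5-dimethoxyphenol | COc1cc(O)c(Cl)c(OC)c1
F2 | step 4 | 1-bromo-5-chloro-2,4-dimethoxybenzene | COc1cc(OC)c(Cl)cc1Br
F3 | step 4 | (5-chloro-2,4-dimethoxyphenyl)magnesium chloride | COc1cc(OC)c(Cl)cc1[Mg]Cl
F4 | step 4 | 4-[(5-chloro-2,4-dimethoxyphenyl)(hydroxy)methyl]-3-methoxy-5-methylphenyl pivalate (racemic) | COc1cc(OC)c(Cl)cc1C(O)c1c(C)cc(OC(=O)C(C)(C)C)cc1OC
F5 | step 2 | 2-hydroxy-4-(methoxymethoxy)-6-methylbenzaldehyde | Cc1cc(OCOC)cc(O)c1C=O
F6 | step 2 | 2-methoxy-4-(methoxymethoxy)-6-methylbenzaldehyde | Cc1cc(OCOC)cc(OC)c1C=O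
F7 | step 2 | 4-hydroxy-2-methoxy-6-methylbenzaldehyde | Cc1cc(O)cc(OC)c1C=O
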